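## Retrosynthetic overview
1. The quinone comes from Teuber oxidation of the 2,6-disubstituted phenol 18. No ring is built: the only ring is the benzene ring of guaiacol, which is carried through and oxidised last.
2. The C13 chain comes from hydrogenation of alkene 16. Disconnecting C4=C5 by cross metathesis gives homoallylic acetate 14 and 1-dodecene 15.
3. The key disconnection is C2–C3: asymmetric allylboration of arylacetaldehyde 8 joins the fragments and sets the (R)-carbinol centre.
4. Aldehyde 8 comes from oxidative cleavage of O-benzyl-o-eugenol 6, which comes from the aromatic Claisen rearrangement of guaiacol allyl ether 3.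

Assumption: CIP analysis of the given SMILES gives (R) at the stereocentre (OAc > CH2-quinone > C13H27 > H). Alkene 16 is an inconsequential E/Z mixture and is drawn as its major E isomer.

## Route

Step 1
Reactants: 1 guaiacol (2-methoxyphenol); 2 allyl bromide
Product: 3 1-(allyloxy)-2-methoxybenzene
Conditions: K2CO3 (1.2 equiv), acetone, reflux, 8 h
Reagents that add atoms: none
Why: Williamson ether synthesis, in which the potassium phenoxide displaces bromide from the unhindered allylic halide by SN2 and O-alkylation is essentially the only pathway in acetone.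

Step 2
Reactants: 3 1-(allyloxy)-2-methoxybenzene
Product: 5 2-allyl-6-methoxyphenol (o-eugenol), via 6-allyl-2-methoxycyclohexa-2,4-dienone 4 (not isolated)
Conditions: neat, N2, 200–230 °C, 1–2 h; then distillation
Reagents that add atoms: none
Why: Aromatic Claisen rearrangement, in which the concerted [3,3]-sigmatropic shift can only end productively at the one free ortho carbon (the other carries OMe) and dienone 4 tautomerises irreversibly to the phenol.

Step 3
Reactants: 5 2-allyl-6-methoxyphenol
Product: 6 1-allyl-2-(benzyloxy)-3-methoxybenzene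
Conditions: BnBr (1.1 equiv), K2CO3 (1.5 equiv), DMF, 60 °C
Reagents that add atoms: benzyl bromide, BrCc1ccccc1
Why: Williamson ether synthesis that masks the phenol with a group which survives osmylation, borane/peroxide, acylation and ruthenium carbenes and later leaves in the same hydrogenation that saturates the chain.

Step 4
Reactants: 6 1-allyl-2-(benzyloxy)-3-methoxybenzene
Product: 8 2-[2-(benzyloxy)-3-methoxyphenyl]acetaldehyde, via racemic 3-[2-(benzyloxy)-3-methoxyphenyl]propane-1,2-diol 7 (not isolated)
Conditions: OsO4 (2 mol %), NaIO4 (4 equiv), 2,6-lutidine (2 equiv), 1,4-dioxane/H2O 3:1, rt; short silica plug, used at once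
Reagents that add atoms: osmium tetroxide, O=[Os](=O)(=O)=O (hands over the O atoms); sodium periodate, [Na+].[O-]I(=O)(=O)=O (restocks the oxo ligands)
Why: Lemieux–Johnson oxidation, in which osmylation of the only alkene gives diol 7, periodate cleaves it in the same flask, and 2,6-lutidine keeps the medium neutral so that the enolisable arylacetaldehyde neither over-oxidises nor self-condenses.

Step 5
Reactants: 8 2-[2-(benzyloxy)-3-methoxyphenyl]acetaldehyde; 9 allylmagnesium bromide; 10 (+)-B-methoxydiisopinocampheylborane (the enantiomer derived from (−)-α-pinene)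
Product: 13 (R)-1-[2-(benzyloxy)-3-methoxyphenyl]pent-4-en-2-ol, via B-allyldiisopinocampheylborane 11 (not isolated), via diisopinocampheylborinate ester 12 (not isolated)
Conditions: 10 (1.4 equiv), 9 (1.3 equiv, 1 M in Et2O), Et2O, 0 °C to rt, 1 h; then 8, Et2O, −78 °C, 3 h; then 3 M NaOH, 30% H2O2, 0 °C to rt
Reagents that add atoms: none
Why: Brown asymmetric allylboration (carbonyl allylation), in which 11 transfers its allyl group through a closed chair Zimmerman–Traxler transition state whose isopinocampheyl groups from (−)-α-pinene expose the Re face of the aldehyde, so the new C2–C3 bond and the (R)-carbinol centre are set together (typically 90–96% ee) before peroxide frees the alcohol from borinate 12.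

Step 6
Reactants: 13 (R)-1-[2-(benzyloxy)-3-methoxyphenyl]pent-4-en-2-ol
Product: 14 (R)-1-[2-(benzyloxy)-3-methoxyphenyl]pent-4-en-2-yl acetate
Conditions: Ac2O (1.5 equiv), Et3N (2 equiv), DMAP (5 mol %), CH2Cl2, 0 °C to rt
Reagents that add atoms: acetic anhydride, CC(=O)OC(C)=O
Why: DMAP-catalysed nucleophilic acyl transfer (esterification) that breaks only the O–H bond, so the C–O bond and the (R) configuration are retained.

Step 7
Reactants: 14 (R)-1-[2-(benzyloxy)-3-methoxyphenyl]pent-4-en-2-yl acetate; 15 1-dodecene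
Product: 16 (R,E)-1-[2-(benzyloxy)-3-methoxyphenyl]pentadec-4-en-2-yl acetate (E/Z mixture)
Conditions: 15 (4 equiv), second-generation Grubbs catalyst RuCl2(=CHPh)(PCy3)(SIMes) (3 mol %), 1,4-benzoquinone (10 mol %), CH2Cl2, 40 °C, 12 h
Reagents that add atoms: none
Why: Olefin cross metathesis, in which two unhindered terminal alkenes exchange alkylidenes with loss of ethylene, excess cheap 15 drives 14 to the cross product, benzoquinone suppresses Ru–H double-bond migration, and the E/Z ratio is irrelevant because the alkene is hydrogenated next.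

Step 8
Reactants: 16 (R,E)-1-[2-(benzyloxy)-3-methoxyphenyl]pentadec-4-en-2-yl acetate
Product: 18 (R)-1-(2-hydroxy-3-methoxyphenyl)pentadecan-2-yl acetate, via saturated benzyl ether 17 (not isolated)
Conditions: H2 (1 atm), 10% Pd/C, EtOAc, rt, 12 h
Reagents that add atoms: none
Why: Heterogeneous catalytic hydrogenation with benzyl ether hydrogenolysis, in which Pd/C first saturates the alkene (17) and then cleaves the benzylic C–O bond while the secondary acetate, which is neither benzylic nor allylic, and its stereocentre are untouched.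

Step 9
Reactants: 18 (R)-1-(2-hydroxy-3-methoxyphenyl)pentadecan-2-yl acetate
Product: 20 2-[(2R)-2-acetoxypentadecyl]-6-methoxy-1,4-benzoquinone, via para-aminooxy dienone adduct 19 (not isolated)
Conditions: potassium nitrosodisulfonate (KSO3)2NO (2.5 equiv), aq. KH2PO4 buffer (pH 6), acetone/H2O, rt, 2–4 h
Reagents that add atoms: potassium nitrosodisulfonate (Fremy's salt), [K+].[K+].[O]N(S(=O)(=O)[O-])S(=O)(=O)[O-]
Why: Teuber oxidation, in which one equivalent of the nitroxyl radical abstracts the phenolic hydrogen and a second couples at the only free position of high spin density (para, both ortho positions being substituted) to give 19, which loses imidodisulfonate to give the 1,4-quinone under near-neutral conditions that spare the acetate and the stereocentre.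

## Compound list
1 | guaiacol (2-methoxyphenol) | COc1ccccc1O | starting material
2 | allyl bromide | C=CCBr | starting material
3 | 1-(allyloxy)-2-methoxybenzene | C=CCOc1ccccc1OC | intermediate
4 | 6-allyl-2-methoxycyclohexa-2,4-dien-1-one (racemic, not isolated) | C=CCC1C=CC=C(OC)C1=O | intermediate
5 | 2-allyl-6-methoxyphenol (o-eugenol) | C=CCc1cccc(OC)c1O | intermediate
6 | 1-allyl-2-(benzyloxy)-3-methoxybenzene | C=CCc1cccc(OC)c1OCc1ccccc1 | intermediate
7 | 3-[2-(benzyloxy)-3-methoxyphenyl]propane-1,2-diol (racemic, not isolated) | OCC(O)Cc1cccc(OC)c1OCc1ccccc1 | intermediate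
8 | 2-[2-(benzyloxy)-3-methoxyphenyl]acetaldehyde | O=CCc1cccc(OC)c1OCc1ccccc1 | intermediate
9 | allylmagnesium bromide | C=CC[Mg]Br | starting material
10 | (+)-B-methoxydiisopinocampheylborane, from (−)-α-pinene | COB([C@H]1C[C@H]2C[C@@H]([C@@H]1C)C2(C)C)[C@H]1C[C@H]2C[C@@H]([C@@H]1C)C2(C)C | starting material
11 | B-allyldiisopinocampheylborane, (−)-α-pinene series (not isolated) | C=CCB([C@H]1C[C@H]2C[C@@H]([C@@H]1C)C2(C)C)[C@H]1C[C@H]2C[C@@H]([C@@H]1C)C2(C)C | intermediate
12 | (R)-1-[2-(benzyloxy)-3-methoxyphenyl]pent-4-en-2-yl diisopinocampheylborinate (not isolated) | C=CC[C@H](Cc1cccc(OC)c1OCc1ccccc1)OB([C@H]1C[C@H]2C[C@@H]([C@@H]1C)C2(C)C)[C@H]1C[C@H]2C[C@@H]([C@@H]1C)C2(C)C | intermediate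
13 | (R)-1-[2-(benzyloxy)-3-methoxyphenyl]pent-4-en-2-ol | C=CC[C@H](Cc1cccc(OC)c1OCc1ccccc1)O | intermediate
14 | (R)-1-[2-(benzyloxy)-3-methoxyphenyl]pent-4-en-2-yl acetate | C=CC[C@H](Cc1cccc(OC)c1OCc1ccccc1)OC(C)=O | intermediate
15 | 1-dodecene | C=CCCCCCCCCCC | starting material
16 | (R,E)-1-[2-(benzyloxy)-3-methoxyphenyl]pentadec-4-en-2-yl acetate (E/Z mixture, E drawn) | CCCCCCCCCC/C=C/C[C@H](Cc1cccc(OC)c1OCc1ccccc1)OC(C)=O | intermediate
17 | (R)-1-[2-(benzyloxy)-3-methoxyphenyl]pentadecan-2-yl acetate (not isolated) | CCCCCCCCCCCCC[C@H](Cc1cccc(OC)c1OCc1ccccc1)OC(C)=O | intermediate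
18 | (R)-1-(2-hydroxy-3-methoxyphenyl)pentadecan-2-yl acetate | CCCCCCCCCCCCC[C@H](Cc1cccc(OC)c1O)OC(C)=O | intermediate
19 | dipotassium salt of the 4-[(disulfonatoamino)oxy]cyclohexa-2,5-dienone adduct of 18 (C4 epimers, not isolated) | CCCCCCCCCCCCC[C@H](CC1=CC(ON(S(=O)(=O)[O-])S(=O)(=O)[O-])C=C(OC)C1=O)OC(C)=O.[K+].[K+] | intermediate
20 | (R)-1-(5-methoxy-3,6-dioxocyclohexa-1,4-dien-1-yl)pentadecan-2-yl acetate | CCCCCCCCCCCCC[C@H](CC1=CC(=O)C=C(OC)C1=O)OC(C)=O | target

## Step count and risks
Total step count: 9. Longest linear sequence: 9 steps (1 to 20).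

**Step 5 is most at risk.**
- Aldehyde 8 is very enolisable, so yield and ee can fall short, and no later intermediate is crystalline enough to upgrade the ee. The ee is checked on 13 by chiral HPLC or Mosher ester.
- The fallback sets out from 8 and comes back at 13. It replaces reagent control by a Claisen condensation followed by catalytic asymmetric hydrogenation.
- Pinnick oxidation (NaClO2, NaH2PO4, 2-methyl-2-butene, tBuOH/H2O) gives 2-[2-(benzyloxy)-3-methoxyphenyl]acetic acid F1.
- 1,1'-Carbonyldiimidazole in THF converts it into the acyl imidazolide F2.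
- F2 undergoes the decarboxylative Claisen condensation with potassium methyl malonate, MgCl2 and Et3N to give methyl 4-[2-(benzyloxy)-3-methoxyphenyl]-3-oxobutanoate F3.
- Noyori hydrogenation (RuCl2[(S)-BINAP], H2 6 bar, MeOH, 50 °C) gives the (S)-β-hydroxy ester F4. The descriptor is S only because CH2CO2Me outranks CH2Ar; the spatial arrangement is that of 13.
- TBSCl/imidazole gives the silyl ether ester F5, iBu2AlH at −78 °C gives the aldehyde F6, and Ph3P=CH2 gives the silyl-protected homoallylic ether F7. Bu4NF then releases 13.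

**Step 7 is second.**
- The cross metathesis is statistical, and any Ru–H isomerisation produces chain-shortened homologues that are hard to separate from 16.
- The fallback sets out from 14 and comes back at 17. It builds the chain by hydroboration and alkyl–alkyl Suzuki–Miyaura coupling instead of metathesis.
- 9-BBN-H in THF at rt adds to the terminal alkene of 14, leaving the acetate untouched, to give the B-alkyl-9-borabicyclononane F8.
- F8 is coupled in the same flask with commercial 1-bromodecane (Pd(OAc)2 4 mol %, PCy3 8 mol %, K3PO4·H2O, THF, rt) to give 17 directly with a defined chain length.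
- 17 is then debenzylated under the conditions of step 8 to give 18.

**Step 4 is third.**
- Aldehyde 8 can over-oxidise or self-condense while it sits with the oxidants.
- The fallback sets out from 6 and comes back at 8. It makes the aldehyde by one-carbon homologation under non-oxidising conditions.
- KOtBu in DMSO at rt isomerises 6 to the conjugated (E)-propenylarene F9.
- The same OsO4/NaIO4 system cleaves it to the non-enolisable, storable 2-(benzyloxy)-3-methoxybenzaldehyde F10.
- Wittig methoxymethylenation ((methoxymethyl)triphenylphosphonium chloride, KOtBu, THF, 0 °C) gives the enol ether F11 as an E/Z mixture.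
- 2 M HCl in THF hydrolyses F11 to 8 immediately before step 5.

## Further compounds
F1 | step 5 | 2-[2-(benzyloxy)-3-methoxyphenyl]acetic acid | OC(=O)Cc1cccc(OC)c1OCc1ccccc1
F2 | step 5 | 2-[2-(benzyloxy)-3-methoxyphenyl]-1-(imidazol-1-yl)ethanone | O=C(Cc1cccc(OC)c1OCc1ccccc1)n1ccnc1
F3 | step 5 | methyl 4-[2-(benzyloxy)-3-methoxyphenyl]-3-oxobutanoate | COC(=O)CC(=O)Cc1cccc(OC)c1OCc1ccccc1
F4 | step 5 | methyl (S)-4-[2-(benzyloxy)-3-methoxyphenyl]-3-hydroxybutanoate | COC(=O)C[C@H](Cc1cccc(OC)c1OCc1ccccc1)O
F5 | step 5 | methyl (S)-4-[2-(benzyloxy)-3-methoxyphenyl]-3-[(tert-butyldimethylsilyl)oxy]butanoate | COC(=O)C[C@H](Cc1cccc(OC)c1OCc1ccccc1)O[Si](C)(C)C(C)(C)C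
F6 | step 5 | (S)-4-[2-(benzyloxy)-3-methoxyphenyl]-3-[(tert-butyldimethylsilyl)oxy]butanal | O=CC[C@H](Cc1cccc(OC)c1OCc1ccccc1)O[Si](C)(C)C(C)(C)C
F7 | step 5 | (R)-{1-[2-(benzyloxy)-3-methoxyphenyl]pent-4-en-2-yl}oxy(tert-butyl)dimethylsilane | C=CC[C@H](Cc1cccc(OC)c1OCc1ccccc1)O[Si](C)(C)C(C)(C)C
F8 | step 7 | (R)-5-(9-borabicyclo[3.3.1]nonan-9-yl)-1-[2-(benzyloxy)-3-methoxyphenyl]pentan-2-yl acetate | C1CC2CCCC(C1)B2CCC[C@H](Cc1cccc(OC)c1OCc1ccccc1)OC(C)=O
F9 | step 4 | (E)-2-(benzyloxy)-1-methoxy-3-(prop-1-en-1-yl)benzene | C/C=C/c1cccc(OC)c1OCc1ccccc1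
F10 | step 4 | 2-(benzyloxy)-3-methoxybenzaldehyde | O=Cc1cccc(OC)c1OCc1ccccc1
F11 | step 4 | 2-(benzyloxy)-1-methoxy-3-(2-methoxyvinyl)benzene (E/Z mixture, E drawn) | CO/C=C/c1cccc(OC)c1OCc1ccccc1
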